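**Plan**
1. Target ring numbering: C1 (O-hydroxytigloyl), C2 (C=O), C3 (C-CH2OH), C4 (=CH), C5 (O-isobutyryl), C6 (i-Pr). Retrosynthetic cuts, in order: side-chain O–Si, C3–CH2OH (Stille), the ester C–O bonds at C1 and C5, and finally ring atom C3 is removed from between C2 and C4.
2. Enabling feature: C2(=O)–C3(X)=C4H is the retron of a dihalocarbene insertion into the C=C of a 1-siloxycyclopentene. C3 is the only ring atom carrying neither oxygen nor a stereocentre, so removing it leaves a cyclopentanone that holds the intact C1/C6/C5 triad.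
3. Forward order: bought cyclopentenone, 3-isopropyl enone, 1,4-hydrosilylation, Rubottom oxidation, kinetic enol silane, :CBr2 ring expansion (5 to 6), the two esters, Stille hydroxymethylation, desilylation.
4. Stereochemistry: only the C5–O centre is bought. Hydride delivered anti to it sets C6 (O and i-Pr cis). Oxygen delivered anti to both sets C1. All this is done on the five-membered ring, where the cis O/i-Pr pair (pseudoaxial and disfavoured in a cyclohexenone) follows from simple facial bias, and the expansion carries the three centres over unchanged.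
5. The (E)-geometry of the side chain comes from a stabilised-ylide Wittig reaction.

Key step: step 6

Assumption: (S)-4-(tert-butyldimethylsilyloxy)cyclopent-2-en-1-one is taken as a catalogue compound, since both enantiomers derive from enzymatic desymmetrisation of cis-cyclopent-4-ene-1,3-diol derivatives.

Step 1
Reactants: 1 (S)-4-(tert-butyldimethylsilyloxy)cyclopent-2-en-1-one
Product: 2 tert-butyl{[(1S,2S)-2-isopropyl-4-(trimethylsilyloxy)cyclopent-3-en-1-yl]oxy}dimethylsilane
Conditions: i-PrMgCl, CuBr·SMe2 (10 mol %), TMSCl, DMPU, THF, −78 °C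
Reagents that add atoms: isopropylmagnesium chloride CC(C)[Mg]Cl; chlorotrimethylsilane C[Si](C)(C)Cl
Why: Copper-catalysed, TMSCl-accelerated conjugate addition of a Grignard reagent to a 4-silyloxycyclopentenone occurs anti to OTBS (a centre erased again in step 2), and immediate O-silylation prevents β-elimination of the silyloxy group.

Step 2
Reactants: 2 tert-butyl{[(1S,2S)-2-isopropyl-4-(trimethylsilyloxy)cyclopent-3-en-1-yl]oxy}dimethylsilane
Product: 3 (S)-4-(tert-butyldimethylsilyloxy)-3-isopropylcyclopent-2-en-1-one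
Conditions: Pd(OAc)2 (10 mol %), O2 (1 atm), DMSO, 25–40 °C
Reagents that add atoms: none
Why: In this Saegusa–Ito oxidation the palladium enolate at C2 can β-hydride-eliminate only towards C3–H, which places the isopropyl group on the enone β-carbon and leaves the silyloxy stereocentre untouched.

Step 3
Reactants: 3 (S)-4-(tert-butyldimethylsilyloxy)-3-isopropylcyclopent-2-en-1-one
Product: 4 tert-butyl{[(1S,2R)-2-isopropyl-4-(triisopropylsilyloxy)cyclopent-3-en-1-yl]oxy}dimethylsilane
Conditions: i-Pr3SiH, Pt2(dvtms)3 (0.5 mol %), toluene, 60 °C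
Reagents that add atoms: triisopropylsilane CC(C)[SiH](C(C)C)C(C)C
Why: Platinum-catalysed 1,4-hydrosilylation of an enone gives the silyl enol ether regiospecifically, and the metal hydride reaches the β-carbon from the face anti to the neighbouring OTBS group, so the isopropyl group ends up cis to OTBS.

Step 4
Reactants: 4 tert-butyl{[(1S,2R)-2-isopropyl-4-(triisopropylsilyloxy)cyclopent-3-en-1-yl]oxy}dimethylsilane
Product: 6 (2R,3S,4S)-4-(tert-butyldimethylsilyloxy)-3-isopropyl-2-(triisopropylsilyloxy)cyclopentan-1-one, via silyloxy epoxide 5 (not isolated)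
Conditions: mCPBA, NaHCO3, hexane/CH2Cl2, −20 → 0 °C
Reagents that add atoms: 3-chloroperbenzoic acid OOC(=O)c1cccc(Cl)c1
Why: In this Rubottom oxidation the peracid epoxidises the enol ether on the face opposite the cis-disposed i-Pr and OTBS groups, and 1,4-silyl migration in 5 gives the α-silyloxy ketone with C2–O trans to i-Pr and TIPS retained as the protecting group.

Step 5
Reactants: 6 (2R,3S,4S)-4-(tert-butyldimethylsilyloxy)-3-isopropyl-2-(triisopropylsilyloxy)cyclopentan-1-one
Product: 7 (3R,4S,5R)-3-(tert-butyldimethylsilyloxy)-4-isopropyl-5-(triisopropylsilyloxy)-1-(trimethylsilyloxy)cyclopent-1-ene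
Conditions: LDA, TMSCl (internal quench), THF, −78 °C; Et3N, pentane work-up
Reagents that add atoms: chlorotrimethylsilane C[Si](C)(C)Cl
Why: Kinetic enolisation removes a proton from the open CH2 rather than from the crowded C–H bearing OTIPS, and instant O-silylation at −78 °C should outrun E1cB loss of the β-OTBS group, as in the usual preparation of γ-silyloxy enone precursors.

Step 6
Reactants: 7 (3R,4S,5R)-3-(tert-butyldimethylsilyloxy)-4-isopropyl-5-(triisopropylsilyloxy)-1-(trimethylsilyloxy)cyclopent-1-ene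
Product: 9 (4R,5S,6R)-2-bromo-4-(tert-butyldimethylsilyloxy)-5-isopropyl-6-(triisopropylsilyloxy)cyclohex-2-en-1-one, via dibromocyclopropane 8 (not isolated)
Conditions: CHBr3 (1.5 equiv), KOt-Bu (1.3 equiv), pentane, −30 → 25 °C; toluene, 60 °C to complete the opening
Reagents that add atoms: bromoform BrC(Br)Br
Why: α-Elimination of HBr from bromoform gives :CBr2, which closes the three-membered ring of 8 by a concerted [2+1] cheletropic addition to the only electron-rich π bond of 7, the C1=C2 silyl enol ether; the face of attack is irrelevant because both new centres become sp2 again. In 8 the lone pair of the C1 oxygen drives a thermally allowed disrotatory 2π electrocyclic opening of the ring-fusion bond with loss of the endo bromide (Woodward–Hoffmann–DePuy rule), and bromide removes the TMS group from the resulting 2-bromo-1-siloxyallyl cation, so the six-membered ring is not closed but arises from the five-membered ring by cleavage of the shared bond, enlarged by the carbene carbon. The closest known reaction type is the dihalocarbene ring expansion of cyclic trimethylsilyl enol ethers to 2-halocycloalk-2-enones. No stereocentre is created: the C–OTIPS, C–i-Pr and C–OTBS centres lie outside the reacting σ/π system and are carried over unchanged, including the cis O/i-Pr pair. The step needs regioselectivity (the carbon must enter between the carbonyl carbon and the CH next to C–OTBS), which is fixed by the enol ether position set in step 5 and by the fact that only the bond opposite CBr2 can open electrocyclically. In one operation the step delivers the ring size, the enone in the correct register with the triad and a C3 halogen handle; base is kept limiting and cold so that enol ether cleavage and loss of silanolate do not compete.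

Step 7
Reactants: 9 (4R,5S,6R)-2-bromo-4-(tert-butyldimethylsilyloxy)-5-isopropyl-6-(triisopropylsilyloxy)cyclohex-2-en-1-one
Product: 10 (4R,5S,6R)-2-bromo-4-hydroxy-5-isopropyl-6-(triisopropylsilyloxy)cyclohex-2-en-1-one
Conditions: HF·pyridine, pyridine/THF, 0 °C → rt
Reagents that add atoms: none
Why: Fluoride-mediated silyl ether cleavage discriminates by bulk at silicon, so buffered HF·pyridine should remove the TBS ether well before the TIPS ether.

Step 8
Reactants: 10 (4R,5S,6R)-2-bromo-4-hydroxy-5-isopropyl-6-(triisopropylsilyloxy)cyclohex-2-en-1-one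
Product: 11 (1R,5R,6S)-3-bromo-6-isopropyl-4-oxo-5-(triisopropylsilyloxy)cyclohex-2-en-1-yl isobutyrate
Conditions: (i-PrCO)2O, DMAP (cat.), pyridine, CH2Cl2, 0 °C → rt
Reagents that add atoms: isobutyric anhydride CC(C)C(=O)OC(=O)C(C)C
Why: DMAP-catalysed acylation touches only the O–H bond of the secondary allylic alcohol, so the configuration at carbon is retained.

Step 9
Reactants: 11 (1R,5R,6S)-3-bromo-6-isopropyl-4-oxo-5-(triisopropylsilyloxy)cyclohex-2-en-1-yl isobutyrate
Product: 12 (1R,5R,6R)-3-bromo-5-hydroxy-6-isopropyl-4-oxocyclohex-2-en-1-yl isobutyrate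
Conditions: 48 % aq. HF, MeCN, 0 °C → rt
Reagents that add atoms: none
Why: Acidic fluoride desilylation removes the carbonyl-activated TIPS ether under conditions that spare the ester, the vinyl bromide and the epimerisable α-carbon, and the trans-1,3 arrangement of the two oxygens rules out acyl migration.

Step 10
Reactants: 13 (tert-butyldimethylsilyloxy)acetaldehyde; 14 ethyl 2-(triphenyl-λ5-phosphanylidene)propanoate
Product: 15 ethyl (E)-4-(tert-butyldimethylsilyloxy)-2-methylbut-2-enoate
Conditions: CH2Cl2, rt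
Reagents that add atoms: none
Why: A Wittig reaction with a stabilised α-branched ylide gives the (E)-trisubstituted enoate, with the CH2OTBS group trans to the ester.

Step 11
Reactants: 15 ethyl (E)-4-(tert-butyldimethylsilyloxy)-2-methylbut-2-enoate
Product: 16 (E)-4-(tert-butyldimethylsilyloxy)-2-methylbut-2-enoic acid
Conditions: LiOH, THF/MeOH/H2O, rt; 1 M HCl to pH 4
Reagents that add atoms: lithium hydroxide [Li+].[OH-]
Why: Saponification of the ethyl ester at room temperature leaves the primary TBS ether and the alkene geometry intact.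

Step 12
Reactants: 12 (1R,5R,6R)-3-bromo-5-hydroxy-6-isopropyl-4-oxocyclohex-2-en-1-yl isobutyrate; 16 (E)-4-(tert-butyldimethylsilyloxy)-2-methylbut-2-enoic acid
Product: 18 (1R,5R,6S)-3-bromo-5-(isobutyryloxy)-6-isopropyl-2-oxocyclohex-3-en-1-yl (E)-4-(tert-butyldimethylsilyloxy)-2-methylbut-2-enoate, via mixed anhydride 17 (not isolated)
Conditions: 2,4,6-Cl3C6H2COCl, Et3N, toluene, rt; then 12, DMAP, toluene, 0 °C → rt
Reagents that add atoms: none
Why: Yamaguchi esterification is the standard way to join a hindered secondary alcohol to an α-branched enoic acid without E/Z scrambling, and it leaves the carbinol configuration unchanged.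

Step 13
Reactants: 18 (1R,5R,6S)-3-bromo-5-(isobutyryloxy)-6-isopropyl-2-oxocyclohex-3-en-1-yl (E)-4-(tert-butyldimethylsilyloxy)-2-methylbut-2-enoate
Product: 19 (1R,5S,6S)-3-(hydroxymethyl)-5-(isobutyryloxy)-6-isopropyl-2-oxocyclohex-3-en-1-yl (E)-4-(tert-butyldimethylsilyloxy)-2-methylbut-2-enoate
Conditions: Bu3SnCH2OH, Pd(PPh3)4 (10 mol %), dioxane, 80 °C
Reagents that add atoms: (tributylstannyl)methanol OC[Sn](CCCC)(CCCC)CCCC
Why: Stille hydroxymethylation of an α-haloenone runs under neutral conditions, oxidative addition into the activated C–Br bond should precede any ionisation of the allylic ester, and the free CH2OH group then needs no protecting group.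

Step 14
Reactants: 19 (1R,5S,6S)-3-(hydroxymethyl)-5-(isobutyryloxy)-6-isopropyl-2-oxocyclohex-3-en-1-yl (E)-4-(tert-butyldimethylsilyloxy)-2-methylbut-2-enoate
Product: 20 (1R,5S,6S)-3-(hydroxymethyl)-5-(isobutyryloxy)-6-isopropyl-2-oxocyclohex-3-en-1-yl (E)-4-hydroxy-2-methylbut-2-enoate
Conditions: HF·pyridine, THF, 0 °C
Reagents that add atoms: none
Why: Mildly acidic fluoride cleavage of a primary allylic TBS ether avoids the basic conditions under which the two acyloxy groups could be lost with aromatisation.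

**Compound list**
1 | (S)-4-(tert-butyldimethylsilyloxy)cyclopent-2-en-1-one | O=C1C[C@H](O[Si](C)(C)C(C)(C)C)C=C1 | starting material
2 | tert-butyl{[(1S,2S)-2-isopropyl-4-(trimethylsilyloxy)cyclopent-3-en-1-yl]oxy}dimethylsilane (i-Pr trans to OTBS) | C1=C(O[Si](C)(C)C)C[C@H](O[Si](C)(C)C(C)(C)C)[C@H]1C(C)C | intermediate
3 | (S)-4-(tert-butyldimethylsilyloxy)-3-isopropylcyclopent-2-en-1-one | O=C1C[C@H](O[Si](C)(C)C(C)(C)C)C(C(C)C)=C1 | intermediate
4 | tert-butyl{[(1S,2R)-2-isopropyl-4-(triisopropylsilyloxy)cyclopent-3-en-1-yl]oxy}dimethylsilane (i-Pr cis to OTBS) | C1=C(O[Si](C(C)C)(C(C)C)C(C)C)C[C@H](O[Si](C)(C)C(C)(C)C)[C@@H]1C(C)C | intermediate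
5 | 3-(tert-butyldimethylsilyloxy)-4-isopropyl-1-(triisopropylsilyloxy)-6-oxabicyclo[3.1.0]hexane, oxirane oxygen anti to i-Pr and OTBS | O2[C@H]1[C@]2(O[Si](C(C)C)(C(C)C)C(C)C)C[C@H](O[Si](C)(C)C(C)(C)C)[C@@H]1C(C)C | intermediate
6 | (2R,3S,4S)-4-(tert-butyldimethylsilyloxy)-3-isopropyl-2-(triisopropylsilyloxy)cyclopentan-1-one | CC(C)[Si](C(C)C)(C(C)C)O[C@H]1C(=O)C[C@H](O[Si](C)(C)C(C)(C)C)[C@@H]1C(C)C | intermediate
7 | (3R,4S,5R)-3-(tert-butyldimethylsilyloxy)-4-isopropyl-5-(triisopropylsilyloxy)-1-(trimethylsilyloxy)cyclopent-1-ene | CC(C)[Si](C(C)C)(C(C)C)O[C@H]1C(O[Si](C)(C)C)=C[C@H](O[Si](C)(C)C(C)(C)C)[C@@H]1C(C)C | intermediate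
8 | 6,6-dibromo-4-(tert-butyldimethylsilyloxy)-3-isopropyl-2-(triisopropylsilyloxy)-1-(trimethylsilyloxy)bicyclo[3.1.0]hexane (CBr2 drawn anti to i-Pr/OTBS; the adduct from either face opens to 9) | CC(C)[Si](C(C)C)(C(C)C)O[C@H]1[C@@]2(O[Si](C)(C)C)C(Br)(Br)[C@H]2[C@H](O[Si](C)(C)C(C)(C)C)[C@@H]1C(C)C | intermediate
9 | (4R,5S,6R)-2-bromo-4-(tert-butyldimethylsilyloxy)-5-isopropyl-6-(triisopropylsilyloxy)cyclohex-2-en-1-one | CC(C)[Si](C(C)C)(C(C)C)O[C@H]1C(=O)C(Br)=C[C@H](O[Si](C)(C)C(C)(C)C)[C@@H]1C(C)C | intermediate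
10 | (4R,5S,6R)-2-bromo-4-hydroxy-5-isopropyl-6-(triisopropylsilyloxy)cyclohex-2-en-1-one | CC(C)[Si](C(C)C)(C(C)C)O[C@H]1C(=O)C(Br)=C[C@H](O)[C@@H]1C(C)C | intermediate
11 | (1R,5R,6S)-3-bromo-6-isopropyl-4-oxo-5-(triisopropylsilyloxy)cyclohex-2-en-1-yl isobutyrate | CC(C)[Si](C(C)C)(C(C)C)O[C@H]1C(=O)C(Br)=C[C@H](OC(=O)C(C)C)[C@@H]1C(C)C | intermediate
12 | (1R,5R,6R)-3-bromo-5-hydroxy-6-isopropyl-4-oxocyclohex-2-en-1-yl isobutyrate | O[C@H]1C(=O)C(Br)=C[C@H](OC(=O)C(C)C)[C@@H]1C(C)C | intermediate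
13 | (tert-butyldimethylsilyloxy)acetaldehyde | O=CCO[Si](C)(C)C(C)(C)C | starting material
14 | ethyl 2-(triphenyl-λ5-phosphanylidene)propanoate | CCOC(=O)C(C)=P(c1ccccc1)(c1ccccc1)c1ccccc1 | starting material
15 | ethyl (E)-4-(tert-butyldimethylsilyloxy)-2-methylbut-2-enoate | C/C(=C\CO[Si](C)(C)C(C)(C)C)C(=O)OCC | intermediate
16 | (E)-4-(tert-butyldimethylsilyloxy)-2-methylbut-2-enoic acid | C/C(=C\CO[Si](C)(C)C(C)(C)C)C(=O)O | intermediate
17 | (E)-4-(tert-butyldimethylsilyloxy)-2-methylbut-2-enoic 2,4,6-trichlorobenzoic anhydride | C/C(=C\CO[Si](C)(C)C(C)(C)C)C(=O)OC(=O)c1c(Cl)cc(Cl)cc1Cl | intermediate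
18 | (1R,5R,6S)-3-bromo-5-(isobutyryloxy)-6-isopropyl-2-oxocyclohex-3-en-1-yl (E)-4-(tert-butyldimethylsilyloxy)-2-methylbut-2-enoate | C/C(=C\CO[Si](C)(C)C(C)(C)C)C(=O)O[C@H]1C(=O)C(Br)=C[C@H](OC(=O)C(C)C)[C@@H]1C(C)C | intermediate
19 | (1R,5S,6S)-3-(hydroxymethyl)-5-(isobutyryloxy)-6-isopropyl-2-oxocyclohex-3-en-1-yl (E)-4-(tert-butyldimethylsilyloxy)-2-methylbut-2-enoate | C/C(=C\CO[Si](C)(C)C(C)(C)C)C(=O)O[C@H]1C(=O)C(CO)=C[C@H](OC(=O)C(C)C)[C@@H]1C(C)C | intermediate
20 | (1R,5S,6S)-3-(hydroxymethyl)-5-(isobutyryloxy)-6-isopropyl-2-oxocyclohex-3-en-1-yl (E)-4-hydroxy-2-methylbut-2-enoate (CNP0254776.1) | C/C(=C\CO)C(=O)O[C@H]1C(=O)C(CO)=C[C@H](OC(=O)C(C)C)[C@@H]1C(C)C | target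

Total step count: 14. Longest linear sequence: 12 (steps 1–9 and 12–14).

**Steps most likely to fail**

Step 6. Carbene capture by the enol ether, which is flanked on both sides by silyloxy groups, may be slow. Alkoxide-induced cleavage of the silyl enol ether, followed by loss of silanolate, could then take over. The fallback sets out from 7 and returns at 9, replacing the ionic halocarbene route with a one-electron opening of a halogen-free cyclopropane. Furukawa-type Simmons–Smith cyclopropanation (Et2Zn, CH2I2) gives the 1-siloxybicyclo[3.1.0]hexane F1. FeCl3 in DMF cleaves the same ring-fusion bond oxidatively to give the ring-expanded 3-chlorocyclohexanone F2. NaOAc in MeOH eliminates to the cyclohexenone F3. Addition of Br2 gives the 2,3-dibromoketone F4, and Et3N dehydrobrominates it to 9.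

Step 5. The enolate may expel the β-silyloxy group, or deprotonation and silyl migration may occur on the oxygenated side. The fallback sets out from 6 and returns at 9, so it bypasses steps 5 and 6 and avoids any β-silyloxy enolate. Lewis-acid-promoted diazoalkane homologation (TMSCHN2, BF3·OEt2, CH2Cl2, −78 °C, Tiffeneau–Demjanov type) expands the ketone, with the unsubstituted CH2 migrating in preference to the hindered, oxygenated CH, to give the α-silyl ketone F5. K2CO3 in MeOH protodesilylates this to the cyclohexanone F6, in which OTBS is now γ to the carbonyl group. Kinetic enolisation (LDA, TMSCl) gives the enol silane F7. Saegusa–Ito oxidation leads to the cyclohexenone F3 described above, which is brominated and dehydrobrominated to 9 in the same way.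

Step 13. Pd(0) may ionise the allylic isobutyrate, transfer of the sp3 group from tin is slow, and heating may cause loss of the carboxylic acids with aromatisation. The fallback sets out from 9 and returns at 19, moving the palladium step ahead of any allylic ester at the cost of one temporary protecting group.
- Stille coupling of 9 with Bu3SnCH2OH gives the hydroxymethyl enone F8.
- PMB trichloroacetimidate with catalytic La(OTf)3 gives the PMB ether F9.
- HF·pyridine gives the allylic alcohol F10.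
- Isobutyric anhydride with DMAP gives the isobutyrate F11.
- Aqueous HF in MeCN gives the α-hydroxy ketone F12.
- Yamaguchi esterification with 16 (through 17) gives the diester F13.
- DDQ in CH2Cl2/buffer removes the PMB group to give 19.

**Further compounds**
F1 | step 6 | 4-(tert-butyldimethylsilyloxy)-3-isopropyl-2-(triisopropylsilyloxy)-1-(trimethylsilyloxy)bicyclo[3.1.0]hexane | CC(C)[Si](C(C)C)(C(C)C)O[C@H]1[C@@]2(O[Si](C)(C)C)C[C@H]2[C@H](O[Si](C)(C)C(C)(C)C)[C@@H]1C(C)C
F2 | step 6 | (4R,5R,6R)-4-(tert-butyldimethylsilyloxy)-3-chloro-5-isopropyl-6-(triisopropylsilyloxy)cyclohexan-1-one (C3 epimers) | CC(C)[Si](C(C)C)(C(C)C)O[C@H]1C(=O)CC(Cl)[C@H](O[Si](C)(C)C(C)(C)C)[C@@H]1C(C)C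
F3 | step 6 | 4-(tert-butyldimethylsilyloxy)-5-isopropyl-6-(triisopropylsilyloxy)cyclohex-2-en-1-one (triad as in 9) | CC(C)[Si](C(C)C)(C(C)C)O[C@H]1C(=O)C=C[C@H](O[Si](C)(C)C(C)(C)C)[C@@H]1C(C)C
F4 | step 6 | 2,3-dibromo-4-(tert-butyldimethylsilyloxy)-5-isopropyl-6-(triisopropylsilyloxy)cyclohexan-1-one (C2/C3 not defined) | CC(C)[Si](C(C)C)(C(C)C)O[C@H]1C(=O)C(Br)C(Br)[C@H](O[Si](C)(C)C(C)(C)C)[C@@H]1C(C)C
F5 | step 5 | 4-(tert-butyldimethylsilyloxy)-5-isopropyl-6-(triisopropylsilyloxy)-2-(trimethylsilyl)cyclohexan-1-one (C2 epimers) | CC(C)[Si](C(C)C)(C(C)C)O[C@H]1C(=O)C([Si](C)(C)C)C[C@H](O[Si](C)(C)C(C)(C)C)[C@@H]1C(C)C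
F6 | step 5 | 4-(tert-butyldimethylsilyloxy)-3-isopropyl-2-(triisopropylsilyloxy)cyclohexan-1-one (triad as in 6) | CC(C)[Si](C(C)C)(C(C)C)O[C@H]1C(=O)CC[C@H](O[Si](C)(C)C(C)(C)C)[C@@H]1C(C)C
F7 | step 5 | 4-(tert-butyldimethylsilyloxy)-5-isopropyl-6-(triisopropylsilyloxy)-1-(trimethylsilyloxy)cyclohex-1-ene | CC(C)[Si](C(C)C)(C(C)C)O[C@H]1C(O[Si](C)(C)C)=CC[C@H](O[Si](C)(C)C(C)(C)C)[C@@H]1C(C)C
F8 | step 13 | 4-(tert-butyldimethylsilyloxy)-2-(hydroxymethyl)-5-isopropyl-6-(triisopropylsilyloxy)cyclohex-2-en-1-one | CC(C)[Si](C(C)C)(C(C)C)O[C@H]1C(=O)C(CO)=C[C@H](O[Si](C)(C)C(C)(C)C)[C@@H]1C(C)C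
F9 | step 13 | 4-(tert-butyldimethylsilyloxy)-5-isopropyl-2-[(4-methoxybenzyloxy)methyl]-6-(triisopropylsilyloxy)cyclohex-2-en-1-one | CC(C)[Si](C(C)C)(C(C)C)O[C@H]1C(=O)C(COCc2ccc(OC)cc2)=C[C@H](O[Si](C)(C)C(C)(C)C)[C@@H]1C(C)C
F10 | step 13 | 4-hydroxy-5-isopropyl-2-[(4-methoxybenzyloxy)methyl]-6-(triisopropylsilyloxy)cyclohex-2-en-1-one | CC(C)[Si](C(C)C)(C(C)C)O[C@H]1C(=O)C(COCc2ccc(OC)cc2)=C[C@H](O)[C@@H]1C(C)C
F11 | step 13 | 6-isopropyl-3-[(4-methoxybenzyloxy)methyl]-4-oxo-5-(triisopropylsilyloxy)cyclohex-2-en-1-yl isobutyrate | CC(C)[Si](C(C)C)(C(C)C)O[C@H]1C(=O)C(COCc2ccc(OC)cc2)=C[C@H](OC(=O)C(C)C)[C@@H]1C(C)C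
F12 | step 13 | 5-hydroxy-6-isopropyl-3-[(4-methoxybenzyloxy)methyl]-4-oxocyclohex-2-en-1-yl isobutyrate | O[C@H]1C(=O)C(COCc2ccc(OC)cc2)=C[C@H](OC(=O)C(C)C)[C@@H]1C(C)C
F13 | step 13 | 5-(isobutyryloxy)-6-isopropyl-3-[(4-methoxybenzyloxy)methyl]-2-oxocyclohex-3-en-1-yl (E)-4-(tert-butyldimethylsilyloxy)-2-methylbut-2-enoate | C/C(=C\CO[Si](C)(C)C(C)(C)C)C(=O)O[C@H]1C(=O)C(COCc2ccc(OC)cc2)=C[C@H](OC(=O)C(C)C)[C@@H]1C(C)C
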